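The hexanoate side chain is disconnected at C3'. Because C3' sits on C8 beside the C7 phenol oxygen, C3'=C8–C7=O7 is a latent o-quinone methide, and C1' can be tied back to O7 in a temporary six-membered ring (O7, C1', C2', C3', C8, C7) that methanol opens later. In one operation a propyl Grignard reagent, an O-Boc salicylaldehyde and a chiral vinyl ether give this ring as a 2-alkoxychroman, forming C3'–propyl, C3'–C2' and O7–C1' and setting C3'. The precursor is a 2,4,6-trioxygenated benzaldehyde with one ortho and one para Boc carbonate and, on the other ortho oxygen, the chiral 2-methylbutanoate ether that later closes the dihydropyranone ring.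

Key step: step 5

Numbering used: chromanone atoms O1 to C8a, side chain C1' (ester carbon) to C6'. The target is (2S,3S,3'R) with trans-2,3-dimethyl groups.

Assumption: the face of vinyl ether 8 that reacts in step 5 is assigned from a steric model of the phenylcyclohexyl group; if the opposite face is preferred, the commercial (1R,2S) alcohol is used in step 4 and nothing else changes.

Step 1
Reactants: 1 2,4,6-trihydroxybenzaldehyde
Product: 2 2-hydroxy-4,6-bis(tert-butoxycarbonyloxy)benzaldehyde
Conditions: Boc2O (2.0 equiv), i-Pr2NEt, DMAP (cat.), THF, −20 → 0 °C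
Reagents that add atoms: di-tert-butyl dicarbonate CC(C)(C)OC(=O)OC(=O)OC(C)(C)C
Why: Base-catalysed O-acylation to aryl carbonates; the para hydroxyl and one ortho hydroxyl react, after which the last ortho hydroxyl is held in a hydrogen bond to the formyl oxygen and is the least nucleophilic, as in the familiar selective bis-protection of this aldehyde.

Step 2
Reactants: 3 tert-butyl (R)-3-hydroxybutanoate
Product: 4 tert-butyl (2R,3R)-3-hydroxy-2-methylbutanoate
Conditions: LiN(i-Pr)2 (2.2 equiv), THF, −78 → −30 °C; then MeI, DMPU, −78 → −10 °C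
Reagents that add atoms: iodomethane CI
Why: Fráter–Seebach alkylation; the lithium-chelated alkoxide enolate is methylated on the face opposite the C3 methyl group, which sets C2 as R (anti) and leaves C3 untouched.

Step 3
Reactants: 2 2-hydroxy-4,6-bis(tert-butoxycarbonyloxy)benzaldehyde; 4 tert-butyl (2R,3R)-3-hydroxy-2-methylbutanoate
Product: 5 tert-butyl (2R,3S)-3-[3,5-bis(tert-butoxycarbonyloxy)-2-formylphenoxy]-2-methylbutanoate
Conditions: PPh3, DIAD, toluene, 0 °C → rt
Reagents that add atoms: none
Why: Mitsunobu etherification; the phenol, made acidic by the formyl and carbonate groups, displaces the oxyphosphonium group at C3 in SN2 fashion, so C3 inverts to S (the future C2 of the chromanone) while C2 is not touched, and the carbonates and the tert-butyl ester are inert to the betaine.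

Step 4
Reactants: 6 (1S,2R)-trans-2-phenylcyclohexanol; 7 ethyl vinyl ether
Product: 8 (1S,2R)-trans-2-phenylcyclohexyl vinyl ether
Conditions: Pd(OCOCF3)2 (1 mol%), 1,10-phenanthroline (1 mol%), Et3N (cat.), ethyl vinyl ether (solvent), reflux, air
Reagents that add atoms: none
Why: Palladium-catalysed transfer vinylation (vinyl ether exchange); the alcohol oxygen adds to the coordinated vinyl ether and ethoxide leaves, the carbinol C–O bond is never broken so both stereocentres are retained, and the excess of 7 drives the exchange.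

Step 5
Reactants: 5 tert-butyl (2R,3S)-3-[3,5-bis(tert-butoxycarbonyloxy)-2-formylphenoxy]-2-methylbutanoate; 8 (1S,2R)-trans-2-phenylcyclohexyl vinyl ether; 9 n-propylmagnesium chloride
Product: 13 tert-butyl (2R,3S)-3-{[(2R,4R)-7-(tert-butoxycarbonyloxy)-2-{[(1S,2R)-2-phenylcyclohexyl]oxy}-4-propylchroman-5-yl]oxy}-2-methylbutanoate (cis-2,4 chroman acetal), via benzylic magnesium alkoxide 10 (not isolated), via benzylic carbonate phenoxide 11 (not isolated), via E o-quinone methide 12 (not isolated)
Conditions: 8 (3 equiv), n-PrMgCl (1.05 equiv), Et2O/toluene, −78 °C → rt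
Reagents that add atoms: none
Why: n-PrMgCl adds to the formyl group at −78 °C far faster than to the hindered tert-butyl ester or the aryl carbonates; the magnesium alkoxide 10 takes over the neighbouring Boc group through a six-membered transition state, and on warming phenoxide 11 expels tert-butyl carbonate to give o-quinone methide 12, which the electron-rich vinyl ether 8 traps in an inverse-electron-demand hetero-Diels–Alder reaction. The closest known reaction type is the Grignard-triggered formation of o-quinone methides from O-Boc salicylaldehydes with in situ [4+2] capture by trans-2-phenylcyclohexyl enol ethers. The single new ring, the six-membered 2-alkoxychroman, closes by a concerted asynchronous [4+2] cycloaddition in which the C–C bond to the former formyl carbon runs ahead of the O–C(acetal) bond and rearomatisation supplies the driving force. The benzylic centre C4 is set by the E geometry of 12 together with the face of 8 that the phenyl group of the auxiliary leaves open, and the acetal centre C2 by the endo position of the alkoxy group, which places it cis to propyl. The step needs one quinone methide, one alkene geometry and one face: only one ortho oxygen carries a Boc group while the other is an inert ether and the para carbonate is out of reach, the bulky magnesium-bound oxygen turns the propyl group outward, and any Z isomer should be drained by a 1,5-hydrogen shift to a styrene, not converted into the C4 epimer.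

Step 6
Reactants: 13 cis-2,4 chroman acetal
Product: 14 tert-butyl (2R,3S)-3-{[(4R)-7-(tert-butoxycarbonyloxy)-2-hydroxy-4-propylchroman-5-yl]oxy}-2-methylbutanoate (lactol as a mixture of anomers)
Conditions: camphorsulfonic acid (0.2 equiv), acetone/H2O (9:1), 40 °C
Reagents that add atoms: water O
Why: Acid-catalysed hydrolysis of the mixed acetal through the cyclic oxocarbenium ion releases the auxiliary alcohol 6 for recovery, while the tert-butyl ester and the aryl carbonate need far stronger acid and C4 is not involved.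

Step 7
Reactants: 14 lactol
Product: 15 tert-butyl (2R,3S)-3-{[(4R)-7-(tert-butoxycarbonyloxy)-2-oxo-4-propylchroman-5-yl]oxy}-2-methylbutanoate (4-propyl-3,4-dihydrocoumarin)
Conditions: (n-Pr)4N[RuO4] (5 mol%), N-methylmorpholine N-oxide, 4 Å MS, CH2Cl2, rt
Reagents that add atoms: none
Why: Ley–Griffith oxidation of the lactol to the δ-lactone under neutral anhydrous conditions; the acetal stereocentre disappears and C4, which is β to the new carbonyl, cannot epimerise.

Step 8
Reactants: 15 4-propyl-3,4-dihydrocoumarin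
Product: 16 (2R,3S)-3-{[(4R)-7-hydroxy-2-oxo-4-propylchroman-5-yl]oxy}-2-methylbutanoic acid
Conditions: CF3CO2H/CH2Cl2 (1:2), Et3SiH (3 equiv), 0 °C → rt
Reagents that add atoms: none
Why: Acidolysis; CF3CO2H cleaves the tert-butyl ester and the aryl tert-butyl carbonate by loss of the tert-butyl cation (and CO2), Et3SiH reduces that cation so the electron-rich ring is not tert-butylated, and the aryl lactone is stable to anhydrous acid.

Step 9
Reactants: 16 hydroxy lactone acid
Product: 17 (2S,3R,10R)-5-hydroxy-2,3-dimethyl-10-propyl-2,3,9,10-tetrahydro-4H,8H-benzo[1,2-b:3,4-b']dipyran-4,8-dione (tricyclic lactone chromanone with cis-2,3-dimethyl groups)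
Conditions: P2O5 in MeSO3H (1:10 w/w), rt
Reagents that add atoms: none
Why: Intramolecular Friedel–Crafts acylation (cyclodehydration); the acylium or mixed anhydride attacks the ring carbon ortho to the ether oxygen, the only site that gives a six-membered ketone and one activated by the flanking hydroxyl and alkoxy groups, C2 is not involved, and any early epimerisation at C3 only anticipates step 10.

Step 10
Reactants: 17 cis tricyclic lactone chromanone
Product: 19 methyl (3R)-3-[(2S,3S)-5,7-dihydroxy-2,3-dimethyl-4-oxochroman-8-yl]hexanoate, via trans tricyclic lactone 18 (not isolated)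
Conditions: MeSO3H (0.2 equiv), CH2Cl2, 40 °C; then Et3N (3 equiv), MeOH, 0 °C → rt; cold pH 5 buffer
Reagents that add atoms: methanol CO
Why: Acid-catalysed enolisation of the chelated ketone should equilibrate C3 towards the 2,3-trans isomer with both methyl groups pseudo-equatorial, with no enolate or phenoxide that could open the O1–C2 bond by E1cB, and amine-promoted methanolysis (transesterification) of the aryl lactone then gives the methyl ester, driven by release of the acidic 7-phenol; residual cis isomer is separated and resubmitted.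

Step 11
Reactants: 19 6-unsubstituted chromanone methyl ester; 20 prenyl bromide
Product: 21 methyl (3R)-3-[(2S,3S)-5,7-dihydroxy-2,3-dimethyl-6-(3-methylbut-2-en-1-yl)-4-oxochroman-8-yl]hexanoate (target)
Conditions: NaOMe (1.1 equiv), MeOH, 0 °C; then 20 (1.5 equiv), 0 °C → rt
Reagents that add atoms: none
Why: C-alkylation of an ambident phenoxide; in methanol the hydrogen-bonded oxygen is shielded, so the allylic bromide is attacked by C6, the only unsubstituted ring carbon and ortho to both oxygens, and tautomerisation restores the arene, while methoxide in methanol cannot change the methyl ester and the single equivalent of base stays bound as phenoxide, which protects C3 and the O1–C2 bond.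

Compound list
1 | 2,4,6-trihydroxybenzaldehyde | O=Cc1c(O)cc(O)cc1O | starting material
2 | 2-hydroxy-4,6-bis(tert-butoxycarbonyloxy)benzaldehyde | O=Cc1c(O)cc(OC(=O)OC(C)(C)C)cc1OC(=O)OC(C)(C)C | intermediate
3 | tert-butyl (R)-3-hydroxybutanoate | C[C@@H](O)CC(=O)OC(C)(C)C | starting material
4 | tert-butyl (2R,3R)-3-hydroxy-2-methylbutanoate | C[C@@H](O)[C@@H](C)C(=O)OC(C)(C)C | intermediate
5 | tert-butyl (2R,3S)-3-[3,5-bis(tert-butoxycarbonyloxy)-2-formylphenoxy]-2-methylbutanoate | O=Cc1c(O[C@@H](C)[C@@H](C)C(=O)OC(C)(C)C)cc(OC(=O)OC(C)(C)C)cc1OC(=O)OC(C)(C)C | intermediate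
6 | (1S,2R)-trans-2-phenylcyclohexanol | O[C@H]1CCCC[C@@H]1c1ccccc1 | starting material
7 | ethyl vinyl ether | C=COCC | starting material
8 | (1S,2R)-trans-2-phenylcyclohexyl vinyl ether | C=CO[C@H]1CCCC[C@@H]1c1ccccc1 | intermediate
9 | n-propylmagnesium chloride | CCC[Mg]Cl | starting material
10 | chloromagnesium alkoxide of the propyl adduct of 5 (both epimers at the carbinol carbon) | CCCC(O[Mg]Cl)c1c(OC(=O)OC(C)(C)C)cc(OC(=O)OC(C)(C)C)cc1O[C@@H](C)[C@@H](C)C(=O)OC(C)(C)C | intermediate
11 | benzylic tert-butyl carbonate with the ortho oxygen as chloromagnesium phenoxide (both epimers) | CCCC(OC(=O)OC(C)(C)C)c1c(O[Mg]Cl)cc(OC(=O)OC(C)(C)C)cc1O[C@@H](C)[C@@H](C)C(=O)OC(C)(C)C | intermediate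
12 | (6E)-6-butylidene-3-(tert-butoxycarbonyloxy)-5-{[(2S,3R)-4-tert-butoxy-3-methyl-4-oxobutan-2-yl]oxy}cyclohexa-2,4-dien-1-one (o-quinone methide) | CCC/C=C1/C(=O)C=C(OC(=O)OC(C)(C)C)C=C1O[C@@H](C)[C@@H](C)C(=O)OC(C)(C)C | intermediate
13 | tert-butyl (2R,3S)-3-{[(2R,4R)-7-(tert-butoxycarbonyloxy)-2-{[(1S,2R)-2-phenylcyclohexyl]oxy}-4-propylchroman-5-yl]oxy}-2-methylbutanoate | CCC[C@@H]1C[C@H](O[C@H]3CCCC[C@@H]3c4ccccc4)Oc2cc(OC(=O)OC(C)(C)C)cc(O[C@@H](C)[C@@H](C)C(=O)OC(C)(C)C)c21 | intermediate
14 | tert-butyl (2R,3S)-3-{[(4R)-7-(tert-butoxycarbonyloxy)-2-hydroxy-4-propylchroman-5-yl]oxy}-2-methylbutanoate (anomer mixture) | CCC[C@@H]1CC(O)Oc2cc(OC(=O)OC(C)(C)C)cc(O[C@@H](C)[C@@H](C)C(=O)OC(C)(C)C)c21 | intermediate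
15 | tert-butyl (2R,3S)-3-{[(4R)-7-(tert-butoxycarbonyloxy)-2-oxo-4-propylchroman-5-yl]oxy}-2-methylbutanoate | CCC[C@@H]1CC(=O)Oc2cc(OC(=O)OC(C)(C)C)cc(O[C@@H](C)[C@@H](C)C(=O)OC(C)(C)C)c21 | intermediate
16 | (2R,3S)-3-{[(4R)-7-hydroxy-2-oxo-4-propylchroman-5-yl]oxy}-2-methylbutanoic acid | CCC[C@@H]1CC(=O)Oc2cc(O)cc(O[C@@H](C)[C@@H](C)C(=O)O)c21 | intermediate
17 | (2S,3R,10R)-5-hydroxy-2,3-dimethyl-10-propyl-2,3,9,10-tetrahydro-4H,8H-benzo[1,2-b:3,4-b']dipyran-4,8-dione (cis-2,3-dimethyl) | CCC[C@@H]1CC(=O)Oc2cc(O)c3c(c21)O[C@@H](C)[C@@H](C)C3=O | intermediate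
18 | (2S,3S,10R)-5-hydroxy-2,3-dimethyl-10-propyl-2,3,9,10-tetrahydro-4H,8H-benzo[1,2-b:3,4-b']dipyran-4,8-dione (trans-2,3-dimethyl) | CCC[C@@H]1CC(=O)Oc2cc(O)c3c(c21)O[C@@H](C)[C@H](C)C3=O | intermediate
19 | methyl (3R)-3-[(2S,3S)-5,7-dihydroxy-2,3-dimethyl-4-oxochroman-8-yl]hexanoate | CCC[C@H](CC(=O)OC)c1c(O)cc(O)c2c1O[C@@H](C)[C@H](C)C2=O | intermediate
20 | prenyl bromide (1-bromo-3-methylbut-2-ene) | CC(C)=CCBr | starting material
21 | methyl (3R)-3-[(2S,3S)-5,7-dihydroxy-2,3-dimethyl-6-(3-methylbut-2-en-1-yl)-4-oxochroman-8-yl]hexanoate | CCC[C@H](CC(=O)OC)c1c(O)c(CC=C(C)C)c(O)c2c1O[C@@H](C)[C@H](C)C2=O | target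

Total step count: 11. Longest linear sequence: 9 steps (1 → 2 → 5 → 13 → 14 → 15 → 16 → 17 → 19 → 21; steps 2 and 4 are side branches).

Steps most likely to fail

Step 5. The ether oxygen flanking the methide carbon may erode the E preference of the quinone methide, the auxiliary may not hold one face of the vinyl ether firmly enough, and the quinone methide may be lost by hydrogen shift before it is trapped. In that case C3' is set by catalytic asymmetric conjugate addition. Setting out from aldehyde 5, Wittig olefination with Ph3P=CHC(O)SEt (toluene, 80 °C) gives S-ethyl (2E)-3-{2,4-bis(tert-butoxycarbonyloxy)-6-[(2S,3R)-4-tert-butoxy-3-methyl-4-oxobutan-2-yl]oxyphenyl}prop-2-enethioate F1. Copper-catalysed enantioselective 1,4-addition of n-PrMgBr (CuI, the Tol-BINAP enantiomer that delivers the 3R product, t-BuOMe, −70 °C) gives S-ethyl (3R)-3-{2,4-bis(tert-butoxycarbonyloxy)-6-[(2S,3R)-4-tert-butoxy-3-methyl-4-oxobutan-2-yl]oxyphenyl}hexanethioate F2. CF3CO2H/Et3SiH then removes both carbonates and the tert-butyl ester, the freed ortho phenol closes the lactone on the thioester with loss of ethanethiol (completed with a trace of Et3N if needed), and the route is rejoined at acid 16.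

Step 3. Elimination of the activated β-hydroxy ester to tert-butyl tiglate, or slow displacement at the hindered carbinol, may take over. The carboxyl group is then carried as a vinyl group, which removes the acidic α-hydrogen. Anti-selective crotylboration of acetaldehyde with (E)-crotylB(Ipc)2 (enantiomer chosen for the 2R,3S product) gives (2R,3S)-3-methylpent-4-en-2-ol F3. Setting out from phenol 2, the same Mitsunobu etherification with this alcohol gives, with inversion, 2-[(2S,3S)-3-methylpent-4-en-2-yl]oxy-4,6-bis(tert-butoxycarbonyloxy)benzaldehyde F4. The operations of steps 5 to 7 then give in turn the vinyl-bearing chroman acetal tert-butyl (2R,4R)-5-[(2S,3S)-3-methylpent-4-en-2-yl]oxy-2-[(1S,2R)-2-phenylcyclohexyl]oxy-4-propylchroman-7-yl carbonate F5, the lactol tert-butyl (4R)-2-hydroxy-5-[(2S,3S)-3-methylpent-4-en-2-yl]oxy-4-propylchroman-7-yl carbonate F6 and the lactone tert-butyl (4R)-5-[(2S,3S)-3-methylpent-4-en-2-yl]oxy-2-oxo-4-propylchroman-7-yl carbonate F7. Lemieux–Johnson cleavage (OsO4 cat., NaIO4, 2,6-lutidine, dioxane/H2O) gives the aldehyde tert-butyl (4R)-5-[(2S,3R)-3-methyl-4-oxobutan-2-yl]oxy-2-oxo-4-propylchroman-7-yl carbonate F8, and Pinnick oxidation (NaClO2, NaH2PO4, 2-methylbut-2-ene, t-BuOH/H2O) gives (2R,3S)-3-{[(4R)-7-(tert-butoxycarbonyloxy)-2-oxo-4-propylchroman-5-yl]oxy}-2-methylbutanoic acid F9. CF3CO2H/Et3SiH removes the remaining carbonate and the route is rejoined at acid 16; any epimerisation next to the aldehyde is harmless because C3 is equilibrated in step 10.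

Step 11. O-alkylation at O7 and dearomatising attack at substituted ring carbons may compete with attack at C6. The prenyl group is then delivered through oxygen. Setting out from 19, palladium-catalysed O-alkylation of the free 7-hydroxyl with tert-butyl 2-methylbut-3-en-2-yl carbonate (Pd(PPh3)4, THF, 0 °C) gives methyl (3R)-3-[(2S,3S)-5-hydroxy-2,3-dimethyl-7-(2-methylbut-3-en-2-yloxy)-4-oxochroman-8-yl]hexanoate F10. Aromatic Claisen rearrangement (toluene, 110 °C) transfers the allyl unit, with its ends exchanged, to C6, the only open ortho position, and gives 21.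

Further compounds
F1 | step 5 | S-ethyl (2E)-3-{2,4-bis(tert-butoxycarbonyloxy)-6-[(2S,3R)-4-tert-butoxy-3-methyl-4-oxobutan-2-yl]oxyphenyl}prop-2-enethioate | CCSC(=O)/C=C/c1c(OC(=O)OC(C)(C)C)cc(OC(=O)OC(C)(C)C)cc1O[C@@H](C)[C@@H](C)C(=O)OC(C)(C)C
F2 | step 5 | S-ethyl (3R)-3-{2,4-bis(tert-butoxycarbonyloxy)-6-[(2S,3R)-4-tert-butoxy-3-methyl-4-oxobutan-2-yl]oxyphenyl}hexanethioate | CCC[C@H](CC(=O)SCC)c1c(OC(=O)OC(C)(C)C)cc(OC(=O)OC(C)(C)C)cc1O[C@@H](C)[C@@H](C)C(=O)OC(C)(C)C
F3 | step 3 | (2R,3S)-3-methylpent-4-en-2-ol | C[C@@H](O)[C@@H](C)C=C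
F4 | step 3 | 2-[(2S,3S)-3-methylpent-4-en-2-yl]oxy-4,6-bis(tert-butoxycarbonyloxy)benzaldehyde | O=Cc1c(O[C@@H](C)[C@@H](C)C=C)cc(OC(=O)OC(C)(C)C)cc1OC(=O)OC(C)(C)C
F5 | step 3 | tert-butyl (2R,4R)-5-[(2S,3S)-3-methylpent-4-en-2-yl]oxy-2-[(1S,2R)-2-phenylcyclohexyl]oxy-4-propylchroman-7-yl carbonate | CCC[C@@H]1C[C@H](O[C@H]3CCCC[C@@H]3c4ccccc4)Oc2cc(OC(=O)OC(C)(C)C)cc(O[C@@H](C)[C@@H](C)C=C)c21
F6 | step 3 | tert-butyl (4R)-2-hydroxy-5-[(2S,3S)-3-methylpent-4-en-2-yl]oxy-4-propylchroman-7-yl carbonate (anomer mixture) | CCC[C@@H]1CC(O)Oc2cc(OC(=O)OC(C)(C)C)cc(O[C@@H](C)[C@@H](C)C=C)c21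
F7 | step 3 | tert-butyl (4R)-5-[(2S,3S)-3-methylpent-4-en-2-yl]oxy-2-oxo-4-propylchroman-7-yl carbonate | CCC[C@@H]1CC(=O)Oc2cc(OC(=O)OC(C)(C)C)cc(O[C@@H](C)[C@@H](C)C=C)c21
F8 | step 3 | tert-butyl (4R)-5-[(2S,3R)-3-methyl-4-oxobutan-2-yl]oxy-2-oxo-4-propylchroman-7-yl carbonate | CCC[C@@H]1CC(=O)Oc2cc(OC(=O)OC(C)(C)C)cc(O[C@@H](C)[C@@H](C)C=O)c21
F9 | step 3 | (2R,3S)-3-{[(4R)-7-(tert-butoxycarbonyloxy)-2-oxo-4-propylchroman-5-yl]oxy}-2-methylbutanoic acid | CCC[C@@H]1CC(=O)Oc2cc(OC(=O)OC(C)(C)C)cc(O[C@@H](C)[C@@H](C)C(=O)O)c21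
F10 | step 11 | methyl (3R)-3-[(2S,3S)-5-hydroxy-2,3-dimethyl-7-(2-methylbut-3-en-2-yloxy)-4-oxochroman-8-yl]hexanoate | CCC[C@H](CC(=O)OC)c1c(OC(C)(C)C=C)cc(O)c2c1O[C@@H](C)[C@H](C)C2=O
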